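The numbers of this flask were set for the occasion; the rest is arithmetic.

Watch the reagent when you repeat this run, not the starting material: its charge is the smaller one, so it is the limiting reagent for the target.

the same everywhere: starting material 0.050 M; reagent 0.0350 M; free catalyst 2.5 mM

| flask | second substrate | time | remark |
|---|---|---|---|
| north-west | 0.0500 M | 2.0 d | everything together in a closed stirred flask, run for 2.0 d |
| west | 0.0500 M |  | a single well-mixed tank run continuously and read at steady state, 2.0 d in it on average |
| north | 0.0500 M (fed, over 2.00 d) | 2.0 d | all but second substrate at the start; second substrate goes in evenly over 2.00 d, the run ends at 2.0 d |
| south-east | 0.0500 M | 2.0 d | plug flow through a tube for 2.0 d, no back-mixing |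

    starting material + free catalyst ⇌ catalyst intermediate A (K1 = 8.1 /M, k1 = 0.0056 /M/s)
    second substrate + free catalyst ⇌ catalyst intermediate B (K2 = 46 /M, k2 = 0.0035 /M/s)
    reagent + catalyst intermediate A → free catalyst + target (k3 = 0.039 /M/s)
    reagent + catalyst intermediate B → free catalyst + second product (k4 = 0.0013 /M/s)
    target + free catalyst ⇌ isomer of the product + free catalyst, rate k5*[free catalyst]*[target] forward; the back reaction follows from the equilibrium constant (K5 = 0.97, k5 = 8.6 × 10⁻⁴ /M/s)

1. the set-up with the highest amount of target at the outlet or at the end, in percent of the starting material put in ("none" if the first two lie within 2 percentage points) (north-west / west / north / south-east / none)
2. amount of target at the outlet or at the end, in percent of the starting material put in, north-west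
3. amount of target at the outlet or at the end, in percent of the starting material put in, west
4. amount of target at the outlet or at the end, in percent of the starting material put in, north
5. amount of target at the outlet or at the end, in percent of the starting material put in, south-east

- the stated concentrations are those of everything mixed, before any reaction; amounts are the same in each set-up
- the feed brings no volume worth counting
- run time (north-west): 2.0 d

I begin with the closed flask, north-west. With reagent at its charge, catalyst intermediate A goes on to target with a half-life of 0.14 h by that step alone, and catalyst intermediate B goes on to second product with a half-life of 0.18 d by that step alone. Both are shorter than the run, so I treat each as quasi-steady, made as fast as it is lost.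

With everything at its charge, the ratio of each intermediate to free catalyst is its binding rate constant times substrate, over its falling-back constant plus its onward rate constant times reagent. That gives 0.136 for intermediate A and 1.44 for intermediate B, so free catalyst is 38.8 % of the catalyst and intermediate B is the resting state.

Now define λ, the reagent decay constant: each onward rate constant times its intermediate's level, summed, 0.602 /d. I hold λ fixed, which is a bet: starting material falls in the top of the first ratio and reagent in the bottom, so they pull opposite ways. Reagent is then pseudo-first-order, and integrating gives exp(−λt) of it left, 30.0 % at the end of the run.

At these levels, 73.9 % of the reagent used goes to target. So I reckon target and isomer together at 36.2 % of the starting material, which is a sum and not target by itself. The tube without back-mixing repeats the closed flask along its length. I stop there: this reckoning is for the closed flask and the tube.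

The forecast names north, with 34.7 % for north-west, 26.1 % for west, 42.9 % for north and 34.7 % for south-east, holding that “Dosing second substrate keeps the catalyst free early”.

The simulation gives north as best, with 35.0 % for north-west, 26.3 % for west, 43.5 % for north and 35.0 % for south-east. In north-west at 2.00 d, the step to target uses reagent 2.9 times as fast as the step to second product, and 28.4 % of the reagent stands. For the same flask read at 30 h, I reckon by exp(−λt) that 47.1 % of its reagent is left, and the simulation gives 46 %. Weigh the reagent carefully: with the other amounts and the time held, south-east's answer has moved 5 points at 0.0278 M and at 0.0436 M.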